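**Retrosynthetic overview**

1. Sikokianin B is a 3,3''-biflavanone. The strategy rests on the C3–C3'' bond: each of its carbons carries a carbonyl carbon (C4 of the unit 1 pyranone ring, C4'' of the unit 2 pyranone ring), the pattern left by syn addition of two acyl groups across a Z C3=C3'' alkene.
2. The unit 2 pyranone ring is opened at C4''–C4a'' (Friedel–Crafts acylation of a C3'' carboxylic acid onto its own 3,5-bis(benzyloxy)phenyl ether); it is the last ring formed.
3. The unit 1 pyranone ring is opened at C4a–C4, C4–C3 and C3''–C4'' in one palladium/CO step from a Z-1,4-diarylbut-2-ene-1,4-diyl bis(aryl ether) with one ortho-iodide; it is the first ring formed, and the step sets C3 and C3''.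
4. The Z-alkene comes from two catalytic asymmetric alkynylations (C2 and C2'' as carbinols), two Mitsunobu etherifications with inversion and a Z-selective semihydrogenation.

Key step: step 8

Remark: the SMILES is read as the (2R,3S,2''R,3''R) isomer, that is 2,3-trans in unit 1 (4-methoxyphenyl flavanone, plain locants) and 2'',3''-cis in unit 2 (4-hydroxyphenyl flavanone, double-primed locants); the ProPhenol antipode for steps 1 and 5 is taken to be whichever one gives the R carbinol.

**Route**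

Step 1
Reactants: 1 4-methoxybenzaldehyde; 2 trimethylsilylacetylene
Product: 3 (R)-1-(4-methoxyphenyl)-3-(trimethylsilyl)prop-2-yn-1-ol
Conditions: Me2Zn, ProPhenol ligand (10 mol%, antipode that gives the R carbinol), Ph3P=O (20 mol%), toluene, 0 °C to rt; aq. NH4Cl
Reagents that add atoms: none
Why: Catalytic asymmetric alkynylation of an aryl aldehyde by an alkynylzinc under dinuclear zinc–ProPhenol catalysis is established for aromatic aldehydes and silylacetylenes, and the chiral catalyst alone chooses the aldehyde face, which sets the carbinol centre as R.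

Step 2
Reactants: 4 3,5-bis(benzyloxy)phenol
Product: 5 3,5-bis(benzyloxy)-2-iodophenol
Conditions: I2 (1.0 equiv), NaHCO3, THF/H2O, 0 °C
Reagents that add atoms: iodine, II
Why: Electrophilic aromatic iodination of the phenoxide goes ortho to the free hydroxyl, and the position between OH and OBn is less crowded than the one between the two OBn groups, so monoiodination at C2 is expected.

Step 3
Reactants: 3 (R)-1-(4-methoxyphenyl)-3-(trimethylsilyl)prop-2-yn-1-ol; 5 3,5-bis(benzyloxy)-2-iodophenol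
Product: 6 (S)-{3-[3,5-bis(benzyloxy)-2-iodophenoxy]-3-(4-methoxyphenyl)prop-1-yn-1-yl}trimethylsilane
Conditions: PPh3, DIAD, toluene, −20 °C to 0 °C
Reagents that add atoms: none
Why: In this Mitsunobu etherification the phenoxide displaces the oxyphosphonium group in an SN2 step with inversion (R carbinol to S aryl ether, the arrangement needed at C2), while toluene and low temperature disfavour ionisation of the 4-methoxybenzylic carbon and the silyl group blocks SN2' attack.

Step 4
Reactants: 6 (S)-{3-[3,5-bis(benzyloxy)-2-iodophenoxy]-3-(4-methoxyphenyl)prop-1-yn-1-yl}trimethylsilane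
Product: 7 (R)-1,5-bis(benzyloxy)-2-iodo-3-{[1-(4-methoxyphenyl)prop-2-yn-1-yl]oxy}benzene
Conditions: K2CO3 (0.2 equiv), MeOH/THF, 0 °C to rt
Reagents that add atoms: none
Why: Methoxide-catalysed protodesilylation of the alkynylsilane leaves the ethers, the iodide and the stereocentre untouched; the descriptor changes from S to R only because ethynyl ranks below aryl.

Step 5
Reactants: 7 (R)-1,5-bis(benzyloxy)-2-iodo-3-{[1-(4-methoxyphenyl)prop-2-yn-1-yl]oxy}benzene; 8 4-(benzyloxy)benzaldehyde
Product: 9 (1R,4S)-1-[4-(benzyloxy)phenyl]-4-[3,5-bis(benzyloxy)-2-iodophenoxy]-4-(4-methoxyphenyl)but-2-yn-1-ol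
Conditions: Me2Zn, ProPhenol ligand (same antipode as in step 1), Ph3P=O, toluene, 0 °C to rt; aq. NH4Cl
Reagents that add atoms: none
Why: The same catalytic asymmetric alkynylation, now with the alkynylzinc of 7, sets the new carbinol centre as R under catalyst control; the distant ether stereocentre has no say and the aryl iodide is inert to Me2Zn.

Step 6
Reactants: 9 (1R,4S)-1-[4-(benzyloxy)phenyl]-4-[3,5-bis(benzyloxy)-2-iodophenoxy]-4-(4-methoxyphenyl)but-2-yn-1-ol; 4 3,5-bis(benzyloxy)phenol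
Product: 10 (1S,4S)-1-[4-(benzyloxy)phenyl]-1-[3,5-bis(benzyloxy)phenoxy]-4-[3,5-bis(benzyloxy)-2-iodophenoxy]-4-(4-methoxyphenyl)but-2-yne
Conditions: PPh3, DIAD, toluene, −20 °C to 0 °C
Reagents that add atoms: none
Why: A second Mitsunobu etherification with SN2 inversion converts the R carbinol into the S aryl ether, the arrangement needed at C2''.

Step 7
Reactants: 10 (1S,4S)-1-[4-(benzyloxy)phenyl]-1-[3,5-bis(benzyloxy)phenoxy]-4-[3,5-bis(benzyloxy)-2-iodophenoxy]-4-(4-methoxyphenyl)but-2-yne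
Product: 11 (1R,4R,Z)-1-[4-(benzyloxy)phenyl]-1-[3,5-bis(benzyloxy)phenoxy]-4-[3,5-bis(benzyloxy)-2-iodophenoxy]-4-(4-methoxyphenyl)but-2-ene
Conditions: H2 (1 atm), Pd/CaCO3 poisoned with Pb(OAc)2 (Lindlar catalyst), quinoline, EtOAc, rt
Reagents that add atoms: none
Why: Lindlar semihydrogenation adds H2 syn to the alkyne and gives the Z-alkene; the flanking tertiary carbons slow further reduction, the benzyl ethers and the aryl iodide should survive the poisoned catalyst, and the centres become R,R by a change of group ranking only.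

Step 8
Reactants: 11 (1R,4R,Z)-1-[4-(benzyloxy)phenyl]-1-[3,5-bis(benzyloxy)phenoxy]-4-[3,5-bis(benzyloxy)-2-iodophenoxy]-4-(4-methoxyphenyl)but-2-ene
Product: 12 methyl (2R,3R)-2-[(2R,3S)-5,7-bis(benzyloxy)-2-(4-methoxyphenyl)-4-oxochroman-3-yl]-3-[4-(benzyloxy)phenyl]-3-[3,5-bis(benzyloxy)phenoxy]propanoate
Conditions: PdCl2(PPh3)2 (10 mol%), CO (40 atm), Et3N (2 equiv), MeOH (4 equiv), MeCN/toluene 1:1, 95 °C
Reagents that add atoms: carbon monoxide, [C-]#[O+] (two molecules); methanol, CO
Why: Proposed new method: zerovalent palladium (formed in situ from PdCl2(PPh3)2) should insert into the C–I bond, take up CO to a divalent aroylpalladium and add this acyl–Pd unit syn across the Z-alkene, which forms C4a–C4 and C4–C3 and leaves palladium on C3''; a second CO insertion with retention at C3'' and methanolysis then give the C3''–CO2Me ester and return zerovalent palladium. The closest known reaction type is the cyclic acylpalladation of ortho-iodoaryl alkenes that carry a terminal vinyl group, ended by carbonylative ester formation; an internal Z-alkene whose alkylpalladium has beta hydrogens and a beta aryloxy group, used to relay stereochemistry, is beyond it. The unit 1 pyranone ring closes in 6-exo-trig mode, C4 bonding to the proximal alkene carbon C3. C3 is set by the C2 stereocentre: allylic 1,3-strain of the Z-alkene keeps the C2–H bond near the alkene plane, the tether oxygen brings the acyl group to one face and the 4-methoxyphenyl group sits pseudo-equatorial on the other, which gives the 2,3-trans ring (3S). C3'' is set by the syn stereospecificity of the acylpalladation together with the retentive CO insertion (3''R), so that with C2'' fixed beforehand the unit 2 ring can only close cis later. The step needs CO insertion into the aryl–palladium bond to outrun 5-exo carbopalladation, and CO capture of the C3'' alkylpalladium to outrun beta-hydride and beta-aryloxide elimination; 40 atm of CO, chelation of palladium by the new C4 ketone oxygen and a small amount of methanol (against early methanolysis of the aroylpalladium) are relied on for this.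

Step 9
Reactants: 12 methyl (2R,3R)-2-[(2R,3S)-5,7-bis(benzyloxy)-2-(4-methoxyphenyl)-4-oxochroman-3-yl]-3-[4-(benzyloxy)phenyl]-3-[3,5-bis(benzyloxy)phenoxy]propanoate
Product: 14 (2R,3R)-2-[(2R,3S)-5,7-bis(benzyloxy)-2-(4-methoxyphenyl)-4-oxochroman-3-yl]-3-[4-(benzyloxy)phenyl]-3-[3,5-bis(benzyloxy)phenoxy]propanoic acid, via trimethylstannyl ester 13 (not isolated)
Conditions: Me3SnOH (8 equiv), ClCH2CH2Cl, 80 °C; then cold 0.1 M aq. HCl wash
Reagents that add atoms: trimethyltin hydroxide, C[Sn](C)(C)O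
Why: Me3SnOH hydrolysis is a mild, nearly neutral acyl–oxygen cleavage of methyl esters that should avoid hydroxide-induced E1cB loss of the C2'' aryloxide, opening of the unit 1 pyranone and epimerisation at C3 or C3''; the tin carboxylate is protonated on the acid wash.

Step 10
Reactants: 14 (2R,3R)-2-[(2R,3S)-5,7-bis(benzyloxy)-2-(4-methoxyphenyl)-4-oxochroman-3-yl]-3-[4-(benzyloxy)phenyl]-3-[3,5-bis(benzyloxy)phenoxy]propanoic acid
Product: 16 (2R,3S,2''R,3''R)-5,7,5'',7''-tetrakis(benzyloxy)-2''-[4-(benzyloxy)phenyl]-2-(4-methoxyphenyl)-3,3''-bichromane-4,4''-dione, via acid chloride 15 (not isolated)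
Conditions: 1-chloro-N,N,2-trimethylprop-1-en-1-amine, CH2Cl2, 0 °C; then SnCl4 (1.1 equiv), −78 °C; aq. NaHCO3
Reagents that add atoms: none
Why: In this intramolecular Friedel–Crafts acylation the acid chloride, made under neutral conditions, attacks the very electron-rich 3,5-bis(benzyloxy)phenyl ether at either of its two equivalent positions ortho to the ether oxygen in a six-membered closure at −78 °C, which forms C4''–C4a'' without touching C2'' or C3'' and so gives the cis unit 2 ring.

Step 11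
Reactants: 16 (2R,3S,2''R,3''R)-5,7,5'',7''-tetrakis(benzyloxy)-2''-[4-(benzyloxy)phenyl]-2-(4-methoxyphenyl)-3,3''-bichromane-4,4''-dione
Product: 17 Sikokianin B
Conditions: H2 (1 atm), 10% Pd/C, EtOAc/MeOH, rt
Reagents that add atoms: none
Why: Catalytic hydrogenolysis cleaves the five benzyl aryl ethers, while the aryl methyl ether, both ketones and the ring C–O bonds should persist at 1 atm and room temperature, and no stereocentre is involved.

**Compound list**

1 | 4-methoxybenzaldehyde | COc1ccc(C=O)cc1 | starting material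
2 | trimethylsilylacetylene | C#C[Si](C)(C)C | starting material
3 | (R)-1-(4-methoxyphenyl)-3-(trimethylsilyl)prop-2-yn-1-ol | COc1ccc([C@@H](O)C#C[Si](C)(C)C)cc1 | intermediate
4 | 3,5-bis(benzyloxy)phenol | Oc1cc(OCc2ccccc2)cc(OCc2ccccc2)c1 | starting material
5 | 3,5-bis(benzyloxy)-2-iodophenol | Oc1cc(OCc2ccccc2)cc(OCc2ccccc2)c1I | intermediate
6 | (S)-{3-[3,5-bis(benzyloxy)-2-iodophenoxy]-3-(4-methoxyphenyl)prop-1-yn-1-yl}trimethylsilane | COc1ccc([C@H](Oc2cc(OCc3ccccc3)cc(OCc3ccccc3)c2I)C#C[Si](C)(C)C)cc1 | intermediate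
7 | (R)-1,5-bis(benzyloxy)-2-iodo-3-{[1-(4-methoxyphenyl)prop-2-yn-1-yl]oxy}benzene | COc1ccc([C@H](Oc2cc(OCc3ccccc3)cc(OCc3ccccc3)c2I)C#C)cc1 | intermediate
8 | 4-(benzyloxy)benzaldehyde | O=Cc1ccc(OCc2ccccc2)cc1 | starting material
9 | (1R,4S)-1-[4-(benzyloxy)phenyl]-4-[3,5-bis(benzyloxy)-2-iodophenoxy]-4-(4-methoxyphenyl)but-2-yn-1-ol | COc1ccc([C@H](Oc2cc(OCc3ccccc3)cc(OCc3ccccc3)c2I)C#C[C@H](O)c2ccc(OCc3ccccc3)cc2)cc1 | intermediate
10 | (1S,4S)-1-[4-(benzyloxy)phenyl]-1-[3,5-bis(benzyloxy)phenoxy]-4-[3,5-bis(benzyloxy)-2-iodophenoxy]-4-(4-methoxyphenyl)but-2-yne | COc1ccc([C@H](Oc2cc(OCc3ccccc3)cc(OCc3ccccc3)c2I)C#C[C@@H](Oc2cc(OCc3ccccc3)cc(OCc3ccccc3)c2)c2ccc(OCc3ccccc3)cc2)cc1 | intermediate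
11 | (1R,4R,Z)-1-[4-(benzyloxy)phenyl]-1-[3,5-bis(benzyloxy)phenoxy]-4-[3,5-bis(benzyloxy)-2-iodophenoxy]-4-(4-methoxyphenyl)but-2-ene | COc1ccc([C@H](Oc2cc(OCc3ccccc3)cc(OCc3ccccc3)c2I)/C=C\[C@@H](Oc2cc(OCc3ccccc3)cc(OCc3ccccc3)c2)c2ccc(OCc3ccccc3)cc2)cc1 | intermediate
12 | methyl (2R,3R)-2-[(2R,3S)-5,7-bis(benzyloxy)-2-(4-methoxyphenyl)-4-oxochroman-3-yl]-3-[4-(benzyloxy)phenyl]-3-[3,5-bis(benzyloxy)phenoxy]propanoate | COc1ccc([C@@H]2Oc3cc(OCc4ccccc4)cc(OCc4ccccc4)c3C(=O)[C@H]2[C@@H](C(=O)OC)[C@@H](Oc2cc(OCc3ccccc3)cc(OCc3ccccc3)c2)c2ccc(OCc3ccccc3)cc2)cc1 | intermediate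
13 | trimethylstannyl ester of acid 14 | COc1ccc([C@@H]2Oc3cc(OCc4ccccc4)cc(OCc4ccccc4)c3C(=O)[C@H]2[C@@H](C(=O)O[Sn](C)(C)C)[C@@H](Oc2cc(OCc3ccccc3)cc(OCc3ccccc3)c2)c2ccc(OCc3ccccc3)cc2)cc1 | intermediate (not isolated)
14 | (2R,3R)-2-[(2R,3S)-5,7-bis(benzyloxy)-2-(4-methoxyphenyl)-4-oxochroman-3-yl]-3-[4-(benzyloxy)phenyl]-3-[3,5-bis(benzyloxy)phenoxy]propanoic acid | COc1ccc([C@@H]2Oc3cc(OCc4ccccc4)cc(OCc4ccccc4)c3C(=O)[C@H]2[C@@H](C(=O)O)[C@@H](Oc2cc(OCc3ccccc3)cc(OCc3ccccc3)c2)c2ccc(OCc3ccccc3)cc2)cc1 | intermediate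
15 | acid chloride of acid 14 | COc1ccc([C@@H]2Oc3cc(OCc4ccccc4)cc(OCc4ccccc4)c3C(=O)[C@H]2[C@@H](C(Cl)=O)[C@@H](Oc2cc(OCc3ccccc3)cc(OCc3ccccc3)c2)c2ccc(OCc3ccccc3)cc2)cc1 | intermediate (not isolated)
16 | (2R,3S,2''R,3''R)-5,7,5'',7''-tetrakis(benzyloxy)-2''-[4-(benzyloxy)phenyl]-2-(4-methoxyphenyl)-3,3''-bichromane-4,4''-dione | COc1ccc([C@@H]2Oc3cc(OCc4ccccc4)cc(OCc4ccccc4)c3C(=O)[C@H]2[C@H]2C(=O)c3c(OCc4ccccc4)cc(OCc4ccccc4)cc3O[C@H]2c2ccc(OCc3ccccc3)cc2)cc1 | intermediate
17 | Sikokianin B | COc1ccc([C@@H]2Oc3cc(O)cc(O)c3C(=O)[C@H]2[C@H]2C(=O)c3c(O)cc(O)cc3O[C@H]2c2ccc(O)cc2)cc1 | target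

**Step count**

Total: 11 steps. Longest linear sequence: 10 steps (steps 1 and 3 to 11, from 4-methoxybenzaldehyde); step 2 is a one-step side branch.

**Steps most likely to fail**

1. Step 8 (Proposed new method).
   - What may go wrong: carbopalladation of the arylpalladium in 5-exo mode before CO is taken up; beta-hydride or beta-aryloxide elimination of the C3'' alkylpalladium before the second CO insertion; methanolysis of the aroylpalladium before it reaches the hindered internal alkene; ionisation of the allylic aryl ethers by zerovalent palladium.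
   - Fallback (known chemistry), from 11 back to 16: iodine–magnesium exchange with i-PrMgCl·LiCl (THF, −20 °C) and a methanol quench remove the iodine and give the iodine-free Z-alkene F1 (on scale F1 would be made directly by using phenol 4 in step 3 as well).
   - Oxidative bis(methoxycarbonylation) with divalent palladium (Pd(O2CCF3)2, an aryl α-diimine ligand, 1,4-benzoquinone, catalytic TsOH, CO 4 bar, MeOH/THF, rt) is a known syn-stereospecific addition of two ester groups to 1,2-disubstituted alkenes and should give the succinate diester F2. Because the two alkene faces differ only in remote para substituents, its face isomer, the diester F3, is expected alongside and has to be separated.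
   - Me3SnOH as in step 9 converts F2 through the bis(trimethylstannyl) ester F4 into the diacid F5.
   - TFAA closes F5 to the cis-disubstituted cyclic anhydride F6. SnCl4 (CH2Cl2, −78 to 0 °C) opens it by Friedel–Crafts attack of one of the two aryl ether rings, to acid 14 when unit 1 closes first or to the isomeric keto acid F7 when unit 2 closes first. Either acid is closed again as in step 10 (through 15, or through the acid chloride F8) to 16.
   - The price is the loss of face control, which the iodide-directed step 8 is designed to supply.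

2. Step 3 (step 6 shares the risk to a lesser degree).
   - What may go wrong: ionisation of the oxyphosphonium intermediate at the 4-methoxybenzylic, propargylic carbon, which erodes the inversion and opens C-alkylation of the electron-rich phenol; slow attack of the hindered ortho-iodophenol makes this worse.
   - Fallback, from 1 back to 7: ethynylmagnesium bromide (THF, 0 °C) gives the racemic propargylic alcohol F9, and Ac2O/Et3N/DMAP gives its acetate F10. Copper-catalysed enantioselective propargylic etherification (CuOTf·0.5C6H6, a chiral pybox ligand of the antipode that gives the R ether, i-Pr2NEt, MeOH, −20 °C) with phenol 5 then gives 7 directly.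
   - Both enantiomers of F10 converge on one allenylidene complex of monovalent copper, and the ligand, not an SN2 event at an ionisable carbon, decides the configuration. Steps 1, 3 and 4 are replaced.

3. Step 9.
   - What may go wrong: the ester carbon is flanked by two tertiary carbons and may resist Me3SnOH; forcing the reaction invites E1cB loss of the C2'' aryloxide, retro-oxa-Michael opening of the unit 1 pyranone and epimerisation at C3 or C3''.
   - Fallback, from 11 back to 14: the hydrolysis is removed by running the carbonylation of step 8 with water in place of methanol (PdCl2(PPh3)2, CO 40 atm, Et3N, H2O, MeCN/toluene, 95 °C), so that the last acylpalladium is hydrolysed and acid 14 is obtained directly after a mild acid wash. No new compound is made.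

**Further compounds**

F1 | step 8 | (1R,4R,Z)-1-[4-(benzyloxy)phenyl]-1,4-bis[3,5-bis(benzyloxy)phenoxy]-4-(4-methoxyphenyl)but-2-ene | COc1ccc([C@H](Oc2cc(OCc3ccccc3)cc(OCc3ccccc3)c2)/C=C\[C@@H](Oc2cc(OCc3ccccc3)cc(OCc3ccccc3)c2)c2ccc(OCc3ccccc3)cc2)cc1
F2 | step 8 | dimethyl (2S,3R)-2-{(R)-[3,5-bis(benzyloxy)phenoxy](4-methoxyphenyl)methyl}-3-{(R)-[4-(benzyloxy)phenyl][3,5-bis(benzyloxy)phenoxy]methyl}butanedioate | COc1ccc([C@H](Oc2cc(OCc3ccccc3)cc(OCc3ccccc3)c2)[C@@H](C(=O)OC)[C@@H](C(=O)OC)[C@@H](Oc2cc(OCc3ccccc3)cc(OCc3ccccc3)c2)c2ccc(OCc3ccccc3)cc2)cc1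
F3 | step 8 | dimethyl (2R,3S)-2-{(R)-[3,5-bis(benzyloxy)phenoxy](4-methoxyphenyl)methyl}-3-{(R)-[4-(benzyloxy)phenyl][3,5-bis(benzyloxy)phenoxy]methyl}butanedioate (face isomer) | COc1ccc([C@H](Oc2cc(OCc3ccccc3)cc(OCc3ccccc3)c2)[C@H](C(=O)OC)[C@H](C(=O)OC)[C@@H](Oc2cc(OCc3ccccc3)cc(OCc3ccccc3)c2)c2ccc(OCc3ccccc3)cc2)cc1
F4 | step 8 | bis(trimethylstannyl) ester of diacid F5 | COc1ccc([C@H](Oc2cc(OCc3ccccc3)cc(OCc3ccccc3)c2)[C@@H](C(=O)O[Sn](C)(C)C)[C@@H](C(=O)O[Sn](C)(C)C)[C@@H](Oc2cc(OCc3ccccc3)cc(OCc3ccccc3)c2)c2ccc(OCc3ccccc3)cc2)cc1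
F5 | step 8 | (2S,3R)-2-{(R)-[3,5-bis(benzyloxy)phenoxy](4-methoxyphenyl)methyl}-3-{(R)-[4-(benzyloxy)phenyl][3,5-bis(benzyloxy)phenoxy]methyl}butanedioic acid | COc1ccc([C@H](Oc2cc(OCc3ccccc3)cc(OCc3ccccc3)c2)[C@@H](C(=O)O)[C@@H](C(=O)O)[C@@H](Oc2cc(OCc3ccccc3)cc(OCc3ccccc3)c2)c2ccc(OCc3ccccc3)cc2)cc1
F6 | step 8 | cis-2,3-disubstituted succinic anhydride of diacid F5 | COc1ccc([C@H](Oc2cc(OCc3ccccc3)cc(OCc3ccccc3)c2)[C@H]2C(=O)OC(=O)[C@H]2[C@@H](Oc2cc(OCc3ccccc3)cc(OCc3ccccc3)c2)c2ccc(OCc3ccccc3)cc2)cc1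
F7 | step 8 | (2S,3R)-2-[(2R,3R)-5,7-bis(benzyloxy)-2-[4-(benzyloxy)phenyl]-4-oxochroman-3-yl]-3-[3,5-bis(benzyloxy)phenoxy]-3-(4-methoxyphenyl)propanoic acid (unit 2 closed, unit 1 open) | COc1ccc([C@H](Oc2cc(OCc3ccccc3)cc(OCc3ccccc3)c2)[C@@H](C(=O)O)[C@H]2C(=O)c3c(OCc4ccccc4)cc(OCc4ccccc4)cc3O[C@H]2c2ccc(OCc3ccccc3)cc2)cc1
F8 | step 8 | acid chloride of keto acid F7 | COc1ccc([C@H](Oc2cc(OCc3ccccc3)cc(OCc3ccccc3)c2)[C@@H](C(Cl)=O)[C@H]2C(=O)c3c(OCc4ccccc4)cc(OCc4ccccc4)cc3O[C@H]2c2ccc(OCc3ccccc3)cc2)cc1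
F9 | step 3 | rac-1-(4-methoxyphenyl)prop-2-yn-1-ol | COc1ccc(C(O)C#C)cc1
F10 | step 3 | rac-1-(4-methoxyphenyl)prop-2-yn-1-yl acetate | COc1ccc(C(OC(C)=O)C#C)cc1
F0 | step 9 | none | none
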